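## Retrosynthetic overview

- The C8 isobutyryl group is added last by C-acylation. The C6 tertiary alcohol comes from α-hydroxylation of a 2-prenylcyclooctane-1,3-dione.
- The cyclooctane is formed by a two-carbon ring expansion of a cyclohexanone TMS enol ether with a prenylacetyl keteniminium ([2+2], then retro-aldol-type opening). This installs C6 (with its prenyl) and C7.
- The enol ether comes from Cu-catalysed, TMSCl-trapped addition of homoprenyl to a 3-methylcyclohexenone. The addition is anti to the C2 prenyl and forms the quaternary C1.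
- The enone comes from an enamine-catalysed Michael/aldol-condensation (Robinson-type) annulation of 5-methylhex-4-enal with an (E)-crotonyl ketone, followed by moving the enone into conjugation with the methyl-bearing carbon. The annulation sets C2.
- All partners derive from 2-methylbut-3-en-2-ol, crotonyl chloride and homoprenyl bromide.

**Assumption:** C4 and C8 are α to ketones and epimerizable, so I assume they equilibrate to the drawn configuration. C6 is set by face-selective hydroxylation (substrate control).

## Route

**Step 1**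
Reactants: 1 2-methylbut-3-en-2-ol; 2 ethyl vinyl ether (excess)
Product: 3 5-methylhex-4-enal
Conditions: Hg(OAc)2 (5 mol %), neat, 35 °C; then 150 °C, sealed tube
Reagents that add atoms: ethyl vinyl ether 2 (C=COCC) supplies the CH2–CHO unit
Why: Vinyl transetherification gives the tertiary allyl vinyl ether, and a Claisen [3,3] shift delivers the CH2CHO unit to the alkene terminus. The product carries a prenyl-type CH2CH=CMe2 chain.

**Step 2**
Reactants: 4 (E)-crotonyl chloride; 5 N,O-dimethylhydroxylamine hydrochloride
Product: 6 (E)-N-methoxy-N-methylbut-2-enamide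
Conditions: pyridine, CH2Cl2, 0 → 23 °C
Reagents that add atoms: 5 (CNOC.Cl)
Why: Standard Weinreb amide formation, so that the next step stops at the ketone.

**Step 3**
Reactants: 6 Weinreb amide; 7 homoprenylmagnesium bromide
Product: 8 (E)-8-methylnona-2,7-dien-4-one, C/C=C/C(=O)CCC=C(C)C
Conditions: THF, 0 → 23 °C; aq. NH4Cl
Reagents that add atoms: 7 (CC(C)=CCC[Mg]Br)
Why: Weinreb ketone synthesis gives the β-methyl enone (Michael acceptor) without over-addition.

**Step 4**
Reactants: 1 2-methylbut-3-en-2-ol; 9 N,N-dimethylacetamide dimethyl acetal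
Product: 10 N,N-dimethyl-5-methylhex-4-enamide
Conditions: xylene, 140 °C, sealed tube
Reagents that add atoms: 9 (CC(OC)(OC)N(C)C) supplies CH2C(=O)NMe2
Why: Eschenmoser–Claisen rearrangement of the tertiary allylic alcohol gives the prenylacetamide that becomes the ketene component.

**Step 5**
Reactants: 3 5-methylhex-4-enal (2 equiv); 8 enone
Product: 11 (4R)-2,4-bis(3-methylbut-2-en-1-yl)-5-methylcyclohex-2-en-1-one, O=C1CC(C)[C@@H](CC=C(C)C)C=C1CC=C(C)C (C5 epimer mixture)
Conditions: (S)-diphenylprolinol TMS ether (20 mol %), 2-nitrobenzoic acid (20 mol %), toluene, 23 °C, 72 h; then pyrrolidine (20 mol %), AcOH (40 mol %), 50 °C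
Reagents that add atoms: none
Why: Enamine-catalysed Michael addition of the aldehyde to the enone, followed by intramolecular aldol condensation (Robinson annulation). The catalyst enantiomer is chosen so that the enamine face selectivity gives the drawn configuration at the prenyl-bearing carbon (target C2). The methyl-bearing centre is epimeric and is destroyed in step 8.

**Step 6**
Reactants: 11 enone
Product: 12 (4S)-2,4-bis(3-methylbut-2-en-1-yl)-5-methylcyclohexan-1-one, O=C1CC(C)[C@@H](CC=C(C)C)CC1CC=C(C)C (epimeric at C2 and C5 of the ring)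
Conditions: L-Selectride, THF, −78 °C; then sat. NH4Cl
Reagents that add atoms: none
Why: Conjugate (1,4-) hydride reduction leaves the isolated trisubstituted alkenes intact. Removing the enone also prevents the later dehydrogenation from aromatizing to a phenol.

**Step 7**
Reactants: 12 ketone
Product: 13 (4S)-trimethyl{[3-methyl-4,6-bis(3-methylbut-2-en-1-yl)cyclohex-1-en-1-yl]oxy}silane, C[Si](C)(C)OC1=CC(C)[C@@H](CC=C(C)C)CC1CC=C(C)C
Conditions: LDA, THF, −78 °C; then TMSCl, Et3N
Reagents that add atoms: chlorotrimethylsilane (C[Si](C)(C)Cl)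
Why: Kinetic deprotonation takes the CH2 rather than the prenyl-bearing methine, giving the less substituted silyl enol ether.

**Step 8**
Reactants: 13 silyl enol ether
Product: 14 (4S)-3-methyl-4,6-bis(3-methylbut-2-en-1-yl)cyclohex-2-en-1-one, CC1=CC(=O)C(CC=C(C)C)C[C@@H]1CC=C(C)C (C6 epimer mixture)
Conditions: Pd(OAc)2 (10 mol %), O2 (1 atm), DMSO, 23 °C
Reagents that add atoms: none
Why: Ito–Saegusa (Larock) oxidation removes the β-H at the methyl-bearing carbon and gives the β-methyl enone. The prenyl-bearing stereocentre (C4 of the enone) is untouched.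

**Step 9**
Reactants: 14 enone; 7 homoprenylmagnesium bromide (3 equiv)
Product: 15 silyl enol ether with quaternary C1, C[Si](C)(C)OC1=C[C@](C)(CCC=C(C)C)[C@@H](CC=C(C)C)CC1CC=C(C)C (C4 epimeric)
Conditions: CuBr·SMe2 (30 mol %), TMSCl, HMPA, THF, −78 → −30 °C; the crude product is filtered through Et3N-treated alumina
Reagents that add atoms: 7 (CC(C)=CCC[Mg]Br); chlorotrimethylsilane (C[Si](C)(C)Cl)
Why: Cu-catalysed, TMSCl-accelerated 1,4-addition occurs trans to the adjacent prenyl group, so the homoprenyl ends up anti to prenyl and the methyl syn, as in the target. It forms the quaternary C1 and traps the enolate regiospecifically as the C5=C8 silyl enol ether needed for the next step.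

**Step 10**
Reactants: 15 silyl enol ether; 10 N,N-dimethyl-5-methylhex-4-enamide (2 equiv)
Product: 16 2-prenylcyclooctane-1,3-dione, CC(C)=CCC[C@]1(C)[C@@H](CC=C(C)C)C[C@H](CC=C(C)C)C(=O)C(CC=C(C)C)C(=O)C1 (C6 enolized; C4 as drawn)
Conditions: Tf2O (2 equiv), 2,4,6-collidine (2.2 equiv), 1,2-dichloroethane, 0 → 80 °C, 12 h; then 1 M HCl, THF, 40 °C
Reagents that add atoms: amide 10 (CN(C)C(=O)CCC=C(C)C); water (O)
Why: Proposed new method: Tf2O activation of amide 10 gives the prenylacetyl keteniminium. The nucleophilic enol-ether carbon C8 attacks it, and ring closure gives a 3-silyloxycyclobutaniminium. This donor–acceptor cyclobutane opens by loss of TMS with cleavage of the fused C5–C8 bond (push–pull, retro-aldol type), giving the ring-expanded enamine/enaminone, which hydrolyses to the 2-prenyl-1,3-dione. The closest known reactions are the Ghosez keteniminium–alkene [2+2] and the de Mayo retro-aldol ring expansion. C1 and C2 are untouched, and C4 (α to the C5 ketone) equilibrates to the drawn configuration under the acidic work-up.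

**Step 11**
Reactants: 16 dione
Product: 17 2-hydroxy-1,3-dione, CC(C)=CCC[C@]1(C)[C@@H](CC=C(C)C)C[C@H](CC=C(C)C)C(=O)[C@](O)(CC=C(C)C)C(=O)C1
Conditions: O2 (1 atm), Cs2CO3, DMF, 23 °C; then P(OEt)3
Reagents that add atoms: dioxygen (O=O)
Why: Enol autoxidation (α-hydroxylation of a 2-alkyl-1,3-diketone). The hydroperoxide is reduced in situ, and O2 attacks the enolate from its less hindered face, which sets the C6 carbinol. The alkenes survive.

**Step 12**
Reactants: 17 hydroxy-diketone; 18 isobutyryl chloride
Product: 19 Hyphenrone F, CC(C)=CCC[C@]1(C)[C@@H](CC=C(C)C)C[C@H](CC=C(C)C)C(=O)[C@](O)(CC=C(C)C)C(=O)[C@H]1C(=O)C(C)C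
Conditions: LiHMDS (2.4 equiv), THF, −78 °C; MgBr2·OEt2; then 18 (1.2 equiv), −78 → 0 °C; aq. NH4Cl
Reagents that add atoms: 18 (CC(C)C(=O)Cl)
Why: The first equivalent of base forms the chelated alkoxide. The kinetic enolate forms at the CH2 (C8) rather than the methine C4, and the magnesium enolate is acylated at carbon (C-acylation of a ketone enolate). The product triketone is enolized, which protects it from over-acylation, and C4/C8 equilibrate to the thermodynamic configuration.

## Compound list

1 | 2-methylbut-3-en-2-ol | CC(C)(O)C=C | starting material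
2 | ethyl vinyl ether | C=COCC | starting material
3 | 5-methylhex-4-enal | CC(C)=CCCC=O | intermediate
4 | (E)-crotonyl chloride | C/C=C/C(=O)Cl | starting material
5 | N,O-dimethylhydroxylamine hydrochloride | CNOC.Cl | starting material
6 | (E)-N-methoxy-N-methylbut-2-enamide | C/C=C/C(=O)N(C)OC | intermediate
7 | homoprenylmagnesium bromide (from 5-bromo-2-methylpent-2-ene) | CC(C)=CCC[Mg]Br | starting material
8 | (E)-8-methylnona-2,7-dien-4-one | C/C=C/C(=O)CCC=C(C)C | intermediate
9 | N,N-dimethylacetamide dimethyl acetal | CC(OC)(OC)N(C)C | starting material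
10 | N,N-dimethyl-5-methylhex-4-enamide | CN(C)C(=O)CCC=C(C)C | intermediate
11 | (4R)-2,4-bis(3-methylbut-2-en-1-yl)-5-methylcyclohex-2-en-1-one | O=C1CC(C)[C@@H](CC=C(C)C)C=C1CC=C(C)C | intermediate
12 | (4S)-2,4-bis(3-methylbut-2-en-1-yl)-5-methylcyclohexan-1-one | O=C1CC(C)[C@@H](CC=C(C)C)CC1CC=C(C)C | intermediate
13 | TMS enol ether of 12 (C5=C8 side) | C[Si](C)(C)OC1=CC(C)[C@@H](CC=C(C)C)CC1CC=C(C)C | intermediate
14 | (4S)-3-methyl-4,6-bis(3-methylbut-2-en-1-yl)cyclohex-2-en-1-one | CC1=CC(=O)C(CC=C(C)C)C[C@@H]1CC=C(C)C | intermediate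
15 | TMS enol ether with quaternary C1 | C[Si](C)(C)OC1=C[C@](C)(CCC=C(C)C)[C@@H](CC=C(C)C)CC1CC=C(C)C | intermediate
16 | 2-prenylcyclooctane-1,3-dione core | CC(C)=CCC[C@]1(C)[C@@H](CC=C(C)C)C[C@H](CC=C(C)C)C(=O)C(CC=C(C)C)C(=O)C1 | intermediate
17 | 2-hydroxy-2-prenylcyclooctane-1,3-dione | CC(C)=CCC[C@]1(C)[C@@H](CC=C(C)C)C[C@H](CC=C(C)C)C(=O)[C@](O)(CC=C(C)C)C(=O)C1 | intermediate
18 | isobutyryl chloride | CC(C)C(=O)Cl | starting material
19 | Hyphenrone F | CC(C)=CCC[C@]1(C)[C@@H](CC=C(C)C)C[C@H](CC=C(C)C)C(=O)[C@](O)(CC=C(C)C)C(=O)[C@H]1C(=O)C(C)C | target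

## Totals

- **Total steps:** 12.
- **Longest linear sequence:** 10 (steps 2, 3, 5, 6, 7, 8, 9, 10, 11, 12: crotonyl chloride → Weinreb amide 6 → enone 8 → 11 → 12 → 13 → 14 → 15 → 16 → 17 → 19).

## Three steps most likely to fail

1. **Step 10 (proposed new ring expansion).** The nucleophilic enol carbon C8 is neopentylic, and the keteniminium may be diverted by the prenyl alkenes.
   - Fallback (known chemistry): use dichloroketene (Cl3CCOCl, Zn–Cu) for the [2+2] with 15, then fluoride-induced retro-aldol opening of the cyclobutanone. Dechlorinate with Zn/AcOH to the parent cyclooctane-1,3-dione, then C-prenylate it (prenyl bromide, base) to reach 16.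
2. **Step 5 (organocatalytic Robinson annulation with a β-methyl enone).** The enone is a poor acceptor for enamine catalysis, and yield and ee may be low. The aldehyde α-stereocentre could also erode during the aldol condensation.
   - Fallback: run the annulation with an achiral amine (pyrrolidine/AcOH) to give racemic 11. Carry it to enone 14 and resolve by preparative chiral-phase HPLC; 14 is a neutral, UV-active enone.
3. **Step 12 (regioselective C-acylation at C8 over C4, with competing O-acylation).**
   - Fallback: form the kinetic enolate of 17 and add isobutyraldehyde. Oxidise the resulting β-hydroxy ketone with Dess–Martin periodinane to the triketone, which avoids O-acylation.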